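Its constants were chosen freely; the flask was simulated.

With 0.900 equiv of reagent, target could not pass that fraction of the charge, for each target holds one reagent and second product holds another.

    starting material + reagent ⇌ target (K1 = 9.29 L mol⁻¹, k1 = 0.262 L mol⁻¹ s⁻¹)
    second substrate + reagent ⇌ second product (K2 = 4.0 L mol⁻¹, k2 = 2.13 L mol⁻¹ s⁻¹)
    starting material + target → side product (k3 = 0.00706 L mol⁻¹ s⁻¹)
    second substrate + protic impurity → quenched substrate (k4 = 7.05 L mol⁻¹ s⁻¹)

| flask | starting material | reagent | second substrate | protic impurity | time | remark |
|---|---|---|---|---|---|---|
| epsilon | 0.10 M | 0.900 equiv | 1.00 equiv (fed, over 10 min) | 2.00 mM | 15 min | all else is in the flask from the start; the feed brings no volume worth counting |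
| gamma | 0.10 M | 0.900 equiv | 1.00 equiv | 2.00 mM | 15 min | everything together at the start |
| beta | 0.10 M (fed, over 10 min) | 0.900 equiv | 1.00 equiv | 2.00 mM | 15 min | all else is in the flask from the start; the feed brings no volume worth counting |

- which flask leads in share of target in target plus side product ("all alike" within 1.5 percentage points) (epsilon / gamma / beta / all alike)
- share of target in target plus side product at the end, epsilon
- share of target in target plus side product at the end, gamma
- share of target in target plus side product at the end, beta

I balanced the reagent in fractions of the starting-material charge: free reagent, target and second product sum to 0.900 equiv before side product forms. I set aside the protic impurity, 2.00% of the charge. Trying 0.450 as free reagent in gamma, I found free starting material 0.705, target 0.295 and second product 0.153, and the balance returned 0.452.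

Target enters both the side-reaction rate and the amount it is held against, so it cancels. I therefore took N, the side product formed per target, a Damköhler number: the side-reaction rate constant times the concentration charged, the free fraction and the time, doubled because one side product counts as two. For gamma, N was 0.896, and the share, one over one plus N, was 52.7%. Epsilon's feed of second substrate does not enter N, so I read epsilon the same. In beta, free starting material and target both grow with the fed part, so their product averages a third of its full value over the feed. That shortened the effective time to 8.33 min, so N fell to 0.498 and the share rose to 66.8%.

One number was not quite enough. The forward half-life of starting material by the first step alone, at gamma's charge, was 0.49 min, far shorter than the feed. But target's half-life by the side reaction, 16 min, was close to the run, so neither fraction stayed put, and I trusted the ranking above the percentages.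

The forecast also named beta, but with higher shares than mine for gamma and beta: 53.8% for epsilon, 54.5% for gamma and 67.5% for beta. Its ground for beta was that “the rate scales with fed A squared, so little side product forms during the feed”.

The simulation put beta ahead, with 51.7% for epsilon, 52.4% for gamma and 66.4% for beta.

At 15.0 min, beta read 0.506 of side product per target, against N of 0.498. The neighbouring flask was beta with 0.060 M of starting material. In its balance a trial of 0.540 as free reagent returned 0.554, so its free fraction came to 0.764, and scaling N by concentration and that fraction gave 0.324, a share of 75.5%. That flask gave 75.3%, with target at 21.4% and side product at 7.01% of its charge.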